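If the added ligand holds catalyst one to one, as a tight-binding inhibitor holds an enzyme, a flask turns over with its free catalyst, not with the catalyst charged.

| flask | starting material | other conformer | catalyst | added ligand | remark | time |
|---|---|---|---|---|---|---|
| theta | 10 mM | 0.25 equiv | 10 mol% | 2 mM | run made earlier |  |
| alpha | 15 mM | 0.25 equiv | 10 mol% | 2 mM | run made earlier |  |
| epsilon | 20 mM | 0.25 equiv | 20 mol% | 2 mM | run made earlier |  |
| flask | 20 mM | 0.250 equiv | 10 mol% | 2.0 mM |  | 15 min |

- theta (time / min: target / %, isomer of the product A / %, starting material / %): 1.50: 1.2, 1.1, 84.0; 4.00: 1.6, 0.5, 75.8; 8.00: 2.2, 1.5, 64.8; 12.0: 3.8, 2.9, 53.9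
- alpha (time / min: target / %, isomer of the product A / %, starting material / %): 1.00: 1.1, 1.0, 81.0; 2.00: 2.2, 1.7, 74.8; 5.00: 4.6, 2.7, 57.0; 12.0: 5.3, 4.5, 31.3
- epsilon (time / min: target / %, isomer of the product A / %, starting material / %): 1.00: 7.0, 5.5, 41.2; 2.00: 8.2, 6.9, 19.3; 5.00: 8.6, 9.4, 1.8; 12.0: 6.2, 8.9, 0.3

(scatter of a reading: 0.3 percentage points)

- the earlier runs were read with a standard deviation of 0.3 percentage points

1. ratio of target to isomer of the product A at 3.0 s
2. ratio of target to isomer of the product A at 15 min

Two readings seem not to fit. Epsilon carries 4.00 times the catalyst of theta, yet, as I read them, its starting material decays at 0.758 min⁻¹ against 0.0426 min⁻¹ in theta, which is 17.8 times faster than theta's.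

Suppose epsilon's ligand is bound; then its excess of catalyst, 2.00 mM, is free, and that gives the decay per unit of free catalyst, 6.32 L mol⁻¹ s⁻¹. So I treat theta's free catalyst as the small part and compute that. Theta's decay makes its free catalyst 0.112 mM, and the balance of bound and unbound forms gives a binding constant of 7.10 mM⁻¹.

In this flask catalyst and ligand are equal, so the same balance gives 0.465 mM, or 23.3% of the charge. This free catalyst, the part of the charge not held by ligand, is what I carry. The flask's 15 min then match 3.49 min of epsilon, where the ratio of target to isomer of the product A reads between 1.19 and 0.915, so I expect about 1. For 3.0 s this reckoning offers no number.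

The forecast says 1.25 at 3.0 s, “assuming no distinct burst selectivity”, and 1 at 15 min.

The flask gives 3.77 and 0.882.

    starting material ⇌ other conformer (K = 0.110, k = 0.00460 s⁻¹)
    starting material + catalyst → catalyst + target (k = 6.20 L mol⁻¹ s⁻¹)
    catalyst + other conformer → catalyst + isomer of the product A (k = 4.10 L mol⁻¹ s⁻¹)
    catalyst + added ligand ⇌ idle complex (K = 6900 L mol⁻¹, k = 340 L mol⁻¹ s⁻¹)
    target ⇌ isomer of the product B (K = 7.20, k = 0.320 s⁻¹)
    target → over-reaction product (k = 0.00710 s⁻¹)

The flask's catalyst stands at 23.5% of its charge, against my 23.3%. The early ratio is where the forecast parts from the flask: the step from target to isomer of the product B lowers that ratio at 3.0 s, which reads 6.17 without the step and 3.77 with it. By 1.50 min the flask already holds 17.2% of isomer of the product B. For the neighbour with 5.0 mM of starting material, my balance gives 0.0419 mM free, 9.01% of this flask's 0.465 mM, or 8.37% of its own charge, and the neighbour's catalyst stands at 8.59%.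

Readings and results were computed for an exercise; noise was put on by code.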